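**Strategy.** The cycloheptane ring is cut at C5–C6 and C7–C8 (daucane numbering; C1 = methylated ring-fusion carbon, C5 = ring-fusion CH). A rhodium-catalysed (5+2) cycloaddition inserts the two carbons of ethynyl-Bpin between C5 and C8 of a siloxy-vinylcyclopropane, the 6-siloxy-6-propenylbicyclo[3.1.0]hexane 13, whose cyclopropane C1–C5–C10 sits on the finished cyclopentane. The step exploits the cis C1–C5 fusion of the five- and seven-membered rings next to quaternary C1. Strain-driven cleavage of C5–C10 with retention at C5 builds the seven-membered ring and leaves boron on C6 and a silyl enol ether at C10 as handles for both tiglates and the C8–C9 epoxide.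

Key step: step 8

Remarks on the chemistry:
- Numbering and faces: C1 (C–CH3, ring fusion), C2 (CHOH), C3 (CH2), C4 (C(OH)iPr), C5 (ring-fusion CH), C6 (CH–OTig), C7 (CH2), C8 (epoxide C–CH3), C9 (epoxide CH), C10 (CH–OTig). β is the face of the C1 methyl group. The target is cis-fused: 1β-CH3, 5β-H, 2β-OH, 4α-OH (4β-iPr), 6β-OTig, 10α-OTig, 8α,9α-epoxide.
- Abbreviations: TBS = tert-butyldimethylsilyl, Tig = (E)-2-methylbut-2-enoyl, Bpin = pinacolatoboryl, Ipc = isopinocampheyl, PMB = 4-methoxybenzyl.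
- Assumption: in the Ipc-boron aldol the Z-enolate made with (+)-Ipc2BOTf is taken to attack the Re face of the aldehyde, which gives the (3S)-carbinol. If the sense is the opposite, the enantiomeric reagent is used and nothing else changes.

**Step 1**
Reactants: 1 (E)-hex-4-en-3-one; 2 3-[(4-methoxybenzyl)oxy]propanal
Product: 5 (3S,4R,6E)-3-hydroxy-1-[(4-methoxybenzyl)oxy]-4-methyloct-6-en-5-one, via Z-boron enolate 3 (not isolated), via boron aldolate 4 (not isolated)
Conditions: (+)-Ipc2BOTf (from (+)-Ipc2BH and TfOH), iPr2NEt, CH2Cl2, −78 °C; then 2, −78 to −20 °C; H2O2, MeOH, pH 7 buffer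
Reagents that add atoms: none
Why: Ipc-boron (Paterson) aldol: the Z-enolate formed on the ethyl side of the enone adds through a chair transition state to give the syn adduct, the Ipc ligands setting the (3S)-carbinol that becomes C2 (the C4 centre of 5 is erased in step 4).

**Step 2**
Reactants: 5 (3S,4R,6E)-3-hydroxy-1-[(4-methoxybenzyl)oxy]-4-methyloct-6-en-5-one
Product: 6 (3S,4R,6E)-1,3-dihydroxy-4-methyloct-6-en-5-one
Conditions: DDQ, CH2Cl2/pH 7 buffer, 0 °C
Reagents that add atoms: none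
Why: Oxidative PMB cleavage (benzylic hydride abstraction, then hydrolysis of the oxocarbenium ion) should free the primary alcohol without touching the enone or the aldol unit.

**Step 3**
Reactants: 6 (3S,4R,6E)-1,3-dihydroxy-4-methyloct-6-en-5-one
Product: 7 (3S,4R,6E)-3-hydroxy-4-methyl-5-oxooct-6-enoic acid
Conditions: TEMPO (cat.), PhI(OAc)2, MeCN/H2O, 20 °C
Reagents that add atoms: water, O
Why: Oxoammonium (TEMPO) oxidation is selective for the primary alcohol and in water runs through the aldehyde hydrate to the acid, leaving the secondary aldol hydroxyl.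

**Step 4**
Reactants: 7 (3S,4R,6E)-3-hydroxy-4-methyl-5-oxooct-6-enoic acid
Product: 9 (3S,4Z,6E)-3,5-bis[(tert-butyldimethylsilyl)oxy]-4-methylocta-4,6-dienoic acid, via silyl ester 8 (not isolated)
Conditions: TBSOTf, Et3N, CH2Cl2, −78 to 0 °C; then MeOH/H2O, K2CO3 (cat.), 0 °C
Reagents that add atoms: tert-butyldimethylsilyl triflate, CC(C)(C)[Si](C)(C)OS(=O)(=O)C(F)(F)F
Why: Silyl triflate/amine soft enolisation (O-silylation of the C10 ketone, then deprotonation at C1) should give the cross-conjugated Z-dienol ether with the bulkier C2 branch cis to OTBS; the hydroxyl and the acid are silylated in the same operation and only the labile silyl ester is hydrolysed on work-up.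

**Step 5**
Reactants: 9 (3S,4Z,6E)-3,5-bis[(tert-butyldimethylsilyl)oxy]-4-methylocta-4,6-dienoic acid
Product: 11 (4S,5Z,7E)-1-diazo-4,6-bis[(tert-butyldimethylsilyl)oxy]-5-methylnona-5,7-dien-2-one, via mixed anhydride 10 (not isolated)
Conditions: isobutyl chloroformate, N-methylmorpholine, THF, −20 °C; then CH2N2, Et2O, 0 °C
Reagents that add atoms: diazomethane, C=[N+]=[N-]
Why: Arndt–Eistert-type acylation of diazomethane by a mixed carbonic anhydride is non-acidic and should spare the silyl dienol ether.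

**Step 6**
Reactants: 11 (4S,5Z,7E)-1-diazo-4,6-bis[(tert-butyldimethylsilyl)oxy]-5-methylnona-5,7-dien-2-one
Product: 12 bicyclo[3.1.0]hexanone (C4 ketone; cyclopropane C1–C5–C10 on the α face; 1β-CH3, 5β-H; C10 with endo OTBS and exo (E)-prop-1-enyl; 2β-OTBS, trans to the cyclopropane)
Conditions: Rh2(OAc)4 (1 mol %), CH2Cl2, 25 °C, slow addition
Reagents that add atoms: none
Why: Intramolecular cyclopropanation of the rhodium carbenoid (C5) onto the electron-rich enol ether C1=C10 closes the cyclopentanone stereospecifically (Z enol ether gives endo OTBS), and A(1,3) strain should put the C2–OTBS group anti to the new cyclopropane, so C2 sets C1 and C5.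

**Step 7**
Reactants: 12 bicyclo[3.1.0]hexanone
Product: 13 6-siloxy-6-propenylbicyclo[3.1.0]hexan-2-ol (as 12, with 4α-OH cis to the cyclopropane and 4β-isopropyl)
Conditions: iPrMgCl, CeCl3, THF, −78 °C
Reagents that add atoms: isopropylmagnesium chloride, CC(C)[Mg]Cl
Why: Organocerium 1,2-addition suppresses enolisation, and the nucleophile should enter from the exo face, anti to the cyclopropane whose endo OTBS covers the other face, which sets C4 (OH α, iPr β).

**Step 8**
Reactants: 13 6-siloxy-6-propenylbicyclo[3.1.0]hexan-2-ol; 14 2-ethynyl-4,4,5,5-tetramethyl-1,3,2-dioxaborolane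
Product: 15 cis-fused bicyclo[5.3.0]deca-6,9-diene (6-Bpin on C6=C7; TBS enol ether C9=C10–OTBS; 8α-CH3; 1β-CH3, 5β-H; 4α-OH, 4β-iPr; 2β-OTBS)
Conditions: [Rh(CO)2Cl]2 (5 mol %), 14 (3 equiv), 1,2-dichloroethane, 60 °C
Reagents that add atoms: none
Why: Oxidative addition of monovalent rhodium into the strained C5–C10 bond gives a rhodacycle with a σ-bond to C5 and a π-allyl over C10–C9–C8; the alkyne inserts at the allyl terminus (C7–C8) and reductive elimination joins C5 to C6. The closest known reaction is the rhodium-catalysed intermolecular (5+2) cycloaddition of 1-siloxy-1-vinylcyclopropanes with alkynes under [Rh(CO)2Cl]2. The seven-membered ring C5–C6–C7–C8–C9–C10–C1 closes by two-bond cycloaddition (five carbons of the vinylcyclopropane plus the two alkyne carbons), driven by release of cyclopropane strain, so no exo/endo cyclisation mode applies. C5 reacts with retention in both oxidative addition and reductive elimination, so the cis C1-methyl/C5-H relation of the bicyclo[3.1.0]hexane becomes the cis ring fusion; C8 (methyl α, from suprafacial addition to the E-propenyl group) is a temporary centre erased in step 11. The step needs cleavage of C5–C10 and not C1–C10, which should follow because rhodium avoids a bond to the fully substituted C1 and the cis C4 hydroxyl can guide it to C5; it also needs boron on C6, which should follow because the bulky Bpin end of the alkyne stays distal to the first-formed C7–C8 bond while the CH end meets the methyl-bearing C8.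

**Step 9**
Reactants: 15 cis-fused bicyclo[5.3.0]deca-6,9-diene
Product: 16 C6 ketone (C9=C10–OTBS enol ether kept; 8α-CH3; 4α-OH; 2β-OTBS)
Conditions: H2O2, NaHCO3, THF/H2O, 0 °C
Reagents that add atoms: hydrogen peroxide, OO
Why: Alkenylboronate oxidation (1,2-shift of C6 from boron to oxygen) gives the enol and hence the C6 ketone under near-neutral conditions that should keep the hindered TBS enol ether and avoid retro-aldol at the C4 carbinol.

**Step 10**
Reactants: 16 C6 ketone
Product: 17 6β-alcohol (C9=C10–OTBS enol ether kept; 4α-OH; 2β-OTBS)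
Conditions: Me4NBH(OAc)3, MeCN/AcOH, −30 °C
Reagents that add atoms: none
Why: Evans–Saksena reduction: the C4 hydroxyl exchanges onto boron and delivers hydride to the α face of C6 through a six-membered transition state, which sets C6 as the 6β-alcohol (anti to 4α-OH).

**Step 11**
Reactants: 17 6β-alcohol
Product: 18 enone (C10 ketone, C8=C9 with 8-CH3; 6β-OH; 4α-OH; 2β-OTBS)
Conditions: Pd(OAc)2 (1.2 equiv), MeCN, 40 °C
Reagents that add atoms: none
Why: Saegusa–Ito oxidation: the silyl enol ether gives a palladium enolate at C9 and syn β-hydride elimination of the β-oriented H8 forms the C8=C9 enone; C1 is quaternary, so no regioisomer can form.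

**Step 12**
Reactants: 18 enone
Product: 19 allylic triol (C8=C9; 4α,6β,10α-triol; 2β-OTBS)
Conditions: NaBH4, CeCl3·7H2O, MeOH, −78 °C
Reagents that add atoms: none
Why: Luche 1,2-reduction; hydride is expected from the convex β face, anti to the C1–C2 ring bond, which sets C10 as the 10α-alcohol.

**Step 13**
Reactants: 19 allylic triol
Product: 20 epoxy triol (8α,9α-epoxide; 4α,6β,10α-triol; 2β-OTBS)
Conditions: VO(acac)2 (cat.), t-BuOOH, CH2Cl2, 0 °C
Reagents that add atoms: tert-butyl hydroperoxide, CC(C)(C)OO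
Why: Hydroxyl-directed vanadium epoxidation: the vanadate ester of the allylic 10α-alcohol delivers oxygen to the same face of C8=C9, which sets C8 and C9.

**Step 14**
Reactants: 20 epoxy triol
Product: 21 6β,10α-bis-tiglate (8α,9α-epoxide; 4α-OH; 2β-OTBS)
Conditions: tiglic acid, 2,4,6-trichlorobenzoyl chloride, Et3N, DMAP, toluene, 60 °C
Reagents that add atoms: tiglic acid, C/C=C(\C)C(=O)O
Why: Yamaguchi esterification acylates the two secondary alcohols through the mixed anhydride and acyl-DMAP species, leaves the tertiary C4–OH, and avoids the ketene pathway that would deconjugate the tiglate.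

**Step 15**
Reactants: 21 6β,10α-bis-tiglate
Product: 22 target, (1S,2S,4R,5S,6S,8S,9R,10R)-8,9-epoxy-2,4-dihydroxydaucane-6,10-diyl bis[(E)-2-methylbut-2-enoate]
Conditions: HF·pyridine, pyridine, THF, 0 to 20 °C
Reagents that add atoms: none
Why: Buffered fluoride cleavage of the Si–O bond should free the 2β-alcohol without opening the epoxide or moving an acyl group.

**Compound list**
1 | (E)-hex-4-en-3-one | C/C=C/C(=O)CC | starting material
2 | 3-[(4-methoxybenzyl)oxy]propanal | COc1ccc(COCCC=O)cc1 | starting material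
3 | Z-boron enolate of 1: bis[(1S,2R,3S,5S)-isopinocampheyl]boron (2Z,4E)-hexa-2,4-dien-3-olate | C/C=C/C(OB([C@H]1C[C@H]2C[C@@H]([C@@H]1C)C2(C)C)[C@H]1C[C@H]2C[C@@H]([C@@H]1C)C2(C)C)=C/C | intermediate
4 | boron aldolate: O-bis(isopinocampheyl)boryl derivative of 5 at the C3 oxygen | C/C=C/C(=O)[C@H](C)[C@@H](OB([C@H]1C[C@H]2C[C@@H]([C@@H]1C)C2(C)C)[C@H]1C[C@H]2C[C@@H]([C@@H]1C)C2(C)C)CCOCc1ccc(OC)cc1 | intermediate
5 | (3S,4R,6E)-3-hydroxy-1-[(4-methoxybenzyl)oxy]-4-methyloct-6-en-5-one | C/C=C/C(=O)[C@H](C)[C@@H](O)CCOCc1ccc(OC)cc1 | intermediate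
6 | (3S,4R,6E)-1,3-dihydroxy-4-methyloct-6-en-5-one | C/C=C/C(=O)[C@H](C)[C@@H](O)CCO | intermediate
7 | (3S,4R,6E)-3-hydroxy-4-methyl-5-oxooct-6-enoic acid | C/C=C/C(=O)[C@H](C)[C@@H](O)CC(=O)O | intermediate
8 | tert-butyldimethylsilyl (3S,4Z,6E)-3,5-bis[(tert-butyldimethylsilyl)oxy]-4-methylocta-4,6-dienoate | C/C=C/C(O[Si](C)(C)C(C)(C)C)=C(C)/[C@@H](O[Si](C)(C)C(C)(C)C)CC(=O)O[Si](C)(C)C(C)(C)C | intermediate
9 | (3S,4Z,6E)-3,5-bis[(tert-butyldimethylsilyl)oxy]-4-methylocta-4,6-dienoic acid | C/C=C/C(O[Si](C)(C)C(C)(C)C)=C(C)/[C@@H](O[Si](C)(C)C(C)(C)C)CC(=O)O | intermediate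
10 | isobutyl carbonic mixed anhydride of 9 | C/C=C/C(O[Si](C)(C)C(C)(C)C)=C(C)/[C@@H](O[Si](C)(C)C(C)(C)C)CC(=O)OC(=O)OCC(C)C | intermediate
11 | (4S,5Z,7E)-1-diazo-4,6-bis[(tert-butyldimethylsilyl)oxy]-5-methylnona-5,7-dien-2-one | C/C=C/C(O[Si](C)(C)C(C)(C)C)=C(C)/[C@@H](O[Si](C)(C)C(C)(C)C)CC(=O)C=[N+]=[N-] | intermediate
12 | bicyclo[3.1.0]hexanone: C4 ketone; cyclopropane C1–C5–C10; 1β-CH3, 5β-H; C10 endo-OTBS, exo-(E)-prop-1-enyl; 2β-OTBS trans to the cyclopropane | C/C=C/[C@@]3(O[Si](C)(C)C(C)(C)C)[C@@]2(C)[C@@H]3C(=O)C[C@@H]2O[Si](C)(C)C(C)(C)C | intermediate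
13 | siloxy-vinylcyclopropane: as 12 with 4α-OH (cis to the cyclopropane) and 4β-isopropyl | C/C=C/[C@@]3(O[Si](C)(C)C(C)(C)C)[C@@]2(C)[C@@H]3[C@](O)(C(C)C)C[C@@H]2O[Si](C)(C)C(C)(C)C | intermediate
14 | 2-ethynyl-4,4,5,5-tetramethyl-1,3,2-dioxaborolane | C#CB1OC(C)(C)C(C)(C)O1 | starting material
15 | cycloadduct: cis-fused bicyclo[5.3.0]deca-6,9-diene; 6-Bpin; 10-OTBS enol ether; 8α-CH3; 1β-CH3; 5β-H; 4α-OH, 4β-iPr; 2β-OTBS | CC3(C)OB(OC3(C)C)C1=C[C@H](C)C=C(O[Si](C)(C)C(C)(C)C)[C@@]2(C)[C@@H]1[C@](O)(C(C)C)C[C@@H]2O[Si](C)(C)C(C)(C)C | intermediate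
16 | 6-ketone: as 15 with C6=O and C7H2 | O=C1C[C@H](C)C=C(O[Si](C)(C)C(C)(C)C)[C@@]2(C)[C@@H]1[C@](O)(C(C)C)C[C@@H]2O[Si](C)(C)C(C)(C)C | intermediate
17 | 6β-alcohol: as 16 with 6β-OH | O[C@H]1C[C@H](C)C=C(O[Si](C)(C)C(C)(C)C)[C@@]2(C)[C@@H]1[C@](O)(C(C)C)C[C@@H]2O[Si](C)(C)C(C)(C)C | intermediate
18 | enone: 4α,6β-dihydroxy-2β-OTBS-daucan-8-en-10-one (cis-fused) | O[C@H]1CC(C)=CC(=O)[C@@]2(C)[C@@H]1[C@](O)(C(C)C)C[C@@H]2O[Si](C)(C)C(C)(C)C | intermediate
19 | allylic triol: 2β-OTBS-daucan-8-ene-4α,6β,10α-triol (cis-fused) | O[C@H]1CC(C)=C[C@H](O)[C@@]2(C)[C@@H]1[C@](O)(C(C)C)C[C@@H]2O[Si](C)(C)C(C)(C)C | intermediate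
20 | epoxy triol: 8α,9α-epoxy-2β-OTBS-daucane-4α,6β,10α-triol | O[C@H]1C[C@]2(C)O[C@@H]2[C@H](O)[C@@]2(C)[C@@H]1[C@](O)(C(C)C)C[C@@H]2O[Si](C)(C)C(C)(C)C | intermediate
21 | 6β,10α-bis-tiglate of 20 (2β-OTBS, 4α-OH) | C/C=C(\C)C(=O)O[C@H]1C[C@]2(C)O[C@@H]2[C@H](OC(=O)/C(C)=C/C)[C@@]2(C)[C@@H]1[C@](O)(C(C)C)C[C@@H]2O[Si](C)(C)C(C)(C)C | intermediate
22 | (1S,2S,4R,5S,6S,8S,9R,10R)-8,9-epoxy-2,4-dihydroxydaucane-6,10-diyl bis[(E)-2-methylbut-2-enoate] | C/C=C(\C)C(=O)O[C@H]1C[C@]2(C)O[C@@H]2[C@H](OC(=O)/C(C)=C/C)[C@@]2(C)[C@@H]1[C@](O)(C(C)C)C[C@@H]2O | target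

**Total step count:** 15. **Longest linear sequence:** 15 steps (1 and 2 to 22).

**Steps most likely to fail**

Step 8. The C5–C10 bond lies between two fully substituted carbons (C1 and C4), so oxidative addition may be slow; thermal ring opening of the siloxycyclopropane or oligomerisation of the alkyne could then outrun the cycloaddition, or the alkyne could insert with the opposite orientation. The fallback moves the cycloaddition one step earlier. It sets out from 12, whose cyclopropane is a donor–acceptor one (C10–OTBS donor, C4 ketone acceptor) and whose C4 is flat. Heating 12 with 14 and [Rh(CO)2Cl]2 in 1,2-dichloroethane should give the C4-ketone cycloadduct F1. Addition of iPrMgCl/CeCl3 at −78 °C should then place isopropyl on C4 from the convex β face, anti to the C5–C6 bond, and the route is rejoined at 15.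

Step 12. Hydride may approach C10 from the α face (conformational change of the cis-fused ring, or delivery by the free C4 alkoxide), which would give the 10β-epimer and misdirect the epoxidation. The fallback inverts C10 instead of relying on facial control. It sets out from 18: Yamaguchi esterification of its only secondary alcohol gives the 6β-tiglate enone F2, and NaBH4/CeCl3 then gives the 10β-allylic alcohol F3. Mitsunobu reaction (4-nitrobenzoic acid, PPh3, DIAD) inverts C10 to the 10α-(4-nitrobenzoate) F4, and K2CO3/MeOH at 0 °C cleaves the activated benzoate selectively to the 10α-alcohol F5. VO(acac)2/t-BuOOH gives the 8α,9α-epoxy alcohol F6, and a second Yamaguchi tigloylation rejoins the route at 21.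

Step 10. Exchange of the hindered tertiary C4 hydroxyl onto boron may be slow, so reduction could stall or proceed by external attack on the convex face to give the C6 epimer; the acidic medium could also slowly protodesilylate the enol ether. The fallback sets C6 by hydrogen delivery instead of hydride delivery. It sets out from 15: hydroxyl-directed hydrogenation of the alkenylboronate with [Ir(cod)(PCy3)(py)]PF6 and H2 in CH2Cl2 should add hydrogen to the α face of C6=C7 and give the 6β-alkylboronate F7. Oxidation with H2O2/NaHCO3 proceeds with retention and rejoins the route at 17.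

**Further compounds**
F1 | step 8 | C4-ketone cycloadduct (as 15 with C4=O in place of C(OH)iPr) | CC3(C)OB(OC3(C)C)C1=C[C@H](C)C=C(O[Si](C)(C)C(C)(C)C)[C@@]2(C)[C@@H]1C(=O)C[C@@H]2O[Si](C)(C)C(C)(C)C
F2 | step 12 | 6β-tiglate of enone 18 | C/C=C(\C)C(=O)O[C@H]1CC(C)=CC(=O)[C@@]2(C)[C@@H]1[C@](O)(C(C)C)C[C@@H]2O[Si](C)(C)C(C)(C)C
F3 | step 12 | 10β-allylic alcohol 6β-tiglate | C/C=C(\C)C(=O)O[C@H]1CC(C)=C[C@@H](O)[C@@]2(C)[C@@H]1[C@](O)(C(C)C)C[C@@H]2O[Si](C)(C)C(C)(C)C
F4 | step 12 | 10α-(4-nitrobenzoate) 6β-tiglate | C/C=C(\C)C(=O)O[C@H]1CC(C)=C[C@H](OC(=O)c3ccc(cc3)[N+](=O)[O-])[C@@]2(C)[C@@H]1[C@](O)(C(C)C)C[C@@H]2O[Si](C)(C)C(C)(C)C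
F5 | step 12 | 10α-allylic alcohol 6β-tiglate | C/C=C(\C)C(=O)O[C@H]1CC(C)=C[C@H](O)[C@@]2(C)[C@@H]1[C@](O)(C(C)C)C[C@@H]2O[Si](C)(C)C(C)(C)C
F6 | step 12 | 8α,9α-epoxy-10α-alcohol 6β-tiglate | C/C=C(\C)C(=O)O[C@H]1C[C@]2(C)O[C@@H]2[C@H](O)[C@@]2(C)[C@@H]1[C@](O)(C(C)C)C[C@@H]2O[Si](C)(C)C(C)(C)C
F7 | step 10 | 6β-alkylboronate (as 15 with C6–C7 saturated, Bpin β) | CC3(C)OB(OC3(C)C)[C@H]1C[C@H](C)C=C(O[Si](C)(C)C(C)(C)C)[C@@]2(C)[C@@H]1[C@](O)(C(C)C)C[C@@H]2O[Si](C)(C)C(C)(C)C
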